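**Retrosynthetic overview**

- Numbering: unit A is the 2-hydroxy-4,5-dimethoxy-7-methylnaphthalene half (axis carbon C1; oxygenated inner ring W, outer ring X). Unit B is the primed half (axis C1', C2' Me, C4' OH, C5' OMe, C6' OH; inner ring Y, outer ring Z). The plan rests on ring Y: its axis carbon C1' and its only oxygenated carbon C4' are para and the C2' methyl lies next to the axis, so ring Y is read as a C1'–O–C4' oxygen bridge plus a two-carbon alkyne whose ester later becomes that methyl.
- The target comes from a benzyl-protected 2'-ester by hydride reduction and hydrogenolysis. The ester comes from a 1-arylisobenzofuran and methyl propiolate (C1'–C2' and C3'–C4' by [4+2], then opening of the bridge at C1').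
- The isobenzofuran is released by acid from a hydroxy acetal. This is made by adding an aryllithium (from 2,3-dihydroxybenzaldehyde, lithiated carbon = future C8a') to the unit A C1 aldehyde, whose formyl carbon is the future C1'.
- The unit A aldehyde comes from 4,5-dimethoxy-7-methyl-2-naphthol, whose ring W is closed by a Diels–Alder reaction of 3-methoxy-5-methylbenzyne with 1,1-dimethoxy-3-silyloxybutadiene.
- Ring order: rings X and Z are bought as benzenes; ring W is closed in step 6, the halves are joined in step 13, and ring Y is closed last in step 14.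

Key step: step 14

Remark: the target is drawn without a descriptor for the C1–C1' axis, which carries four ortho substituents; the racemic biaryl is assumed to be wanted, and the molecule has no stereocentre.

**Route**

Step 1
Reactants: 1 3-methoxy-5-methylphenol
Product: 2 3-methoxy-5-methylphenyl N-isopropylcarbamate
Conditions: i-PrNCO, Et3N (cat.), CH2Cl2, rt
Reagents that add atoms: isopropyl isocyanate, CC(C)N=C=O
Why: Base-catalysed addition of the phenol to the isocyanate (carbamoylation) should give the N–H carbamate, which serves as a directing group that can later be removed under mild conditions.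

Step 2
Reactants: 2 3-methoxy-5-methylphenyl N-isopropylcarbamate
Product: 6 3-methoxy-5-methyl-2-(trimethylsilyl)phenyl N-isopropylcarbamate, via N-silyl carbamate 3 (not isolated), via ortho-lithio N-silyl carbamate 4 (not isolated), via N,C-bis(silyl) carbamate 5 (not isolated)
Conditions: TMSOTf, TMEDA, Et2O, 0 °C to rt; n-BuLi, TMEDA, −78 °C; TMSCl, −78 °C to rt; aq. NaHSO4
Reagents that add atoms: chlorotrimethylsilane, C[Si](C)(C)Cl
Why: Directed ortho-metalation: after N-silylation the carbamate and the methoxy group together direct n-BuLi to the carbon between them, TMSCl traps the aryllithium, and aqueous acid removes the N-silyl group.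

Step 3
Reactants: 6 3-methoxy-5-methyl-2-(trimethylsilyl)phenyl N-isopropylcarbamate
Product: 8 3-methoxy-5-methyl-2-(trimethylsilyl)phenyl trifluoromethanesulfonate, via silyl phenol 7 (not isolated)
Conditions: DBU, Et2NH, MeCN, 40 °C; then PhNTf2, rt
Reagents that add atoms: N-phenylbis(trifluoromethanesulfonimide), O=S(=O)(N(c1ccccc1)S(=O)(=O)C(F)(F)F)C(F)(F)F
Why: DBU should cleave the N–H carbamate by base-induced elimination through the carbamate anion to the phenoxide and isopropyl isocyanate, which diethylamine scavenges as a urea, and the phenoxide is then O-triflated to give an ortho-silylaryl triflate aryne precursor.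

Step 4
Reactants: 9 1,1-dimethoxyethene (2.2 equiv)
Product: 10 4,4-dimethoxybut-3-en-2-one
Conditions: AcCl, Et2O, 0 °C to rt
Reagents that add atoms: acetyl chloride, CC(Cl)=O
Why: C-acylation of the nucleophilic ketene acetal by the acid chloride (McElvain acylation) should give the beta,beta-dimethoxy enone, the second equivalent of acetal taking up the HCl as methyl acetate and chloromethane.

Step 5
Reactants: 10 4,4-dimethoxybut-3-en-2-one
Product: 12 1,1-dimethoxy-3-(trimethylsilyloxy)buta-1,3-diene, via lithium dienolate 11 (not isolated)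
Conditions: LiN(i-Pr)2, THF, −78 °C; TMSCl, −78 °C to rt
Reagents that add atoms: chlorotrimethylsilane, C[Si](C)(C)Cl
Why: Kinetic deprotonation of the methyl ketone and O-silylation of the enolate (silyl enol ether formation) should give the 2-silyloxy diene, which is distilled and used fresh.

Step 6
Reactants: 8 3-methoxy-5-methyl-2-(trimethylsilyl)phenyl trifluoromethanesulfonate; 12 1,1-dimethoxy-3-(trimethylsilyloxy)buta-1,3-diene (3 equiv)
Product: 15 4,5-dimethoxy-7-methylnaphthalen-2-ol, via 3-methoxy-5-methylbenzyne 13 (not isolated), via dihydronaphthalene cycloadduct 14 (not isolated)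
Conditions: CsF, MeCN, rt; then 1 M HCl, THF, rt
Reagents that add atoms: none
Why: Fluoride-induced elimination gives the aryne, which should undergo an aryne Diels–Alder reaction with the electron-rich diene, the nucleophilic CH2 terminus bonding to the aryne carbon remote from the methoxy group as is usual for 3-alkoxybenzynes so that the acetal carbon ends up peri to that methoxy, and acid then removes methanol and the silyl group to aromatise ring W.

Step 7
Reactants: 15 4,5-dimethoxy-7-methylnaphthalen-2-ol
Product: 16 2-hydroxy-4,5-dimethoxy-7-methyl-1-naphthaldehyde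
Conditions: MgCl2, Et3N, (CH2O)n, MeCN, reflux; aq. HCl
Reagents that add atoms: paraformaldehyde (as formaldehyde), C=O
Why: Magnesium-phenoxide-directed ortho-formylation (Casnati–Skattebøl) should deliver formaldehyde to C1, the ortho position that 2-naphthols use because of the higher C1–C2 bond order and that is also para to the C4 methoxy group, and a second formaldehyde oxidises the hydroxymethyl chelate to the aldehyde.

Step 8
Reactants: 16 2-hydroxy-4,5-dimethoxy-7-methyl-1-naphthaldehyde
Product: 17 2-benzyloxy-4,5-dimethoxy-7-methyl-1-naphthaldehyde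
Conditions: BnBr, K2CO3, DMF, 60 °C
Reagents that add atoms: benzyl bromide, BrCc1ccccc1
Why: Williamson etherification of the hydrogen-bonded naphthol should proceed in warm DMF, as for 2-hydroxy-1-naphthaldehyde itself.

Step 9
Reactants: 18 2,3-dihydroxybenzaldehyde
Product: 20 3-benzyloxy-2-hydroxybenzaldehyde, via disodium dianion 19 (not isolated)
Conditions: NaH (2.2 equiv), DMSO, rt; BnBr (1.0 equiv); aq. HCl
Reagents that add atoms: benzyl bromide, BrCc1ccccc1
Why: In the dianion the C2 phenoxide is chelated and conjugated to the formyl group, so one equivalent of benzyl bromide should alkylate the more basic C3 phenoxide (regioselective Williamson etherification).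

Step 10
Reactants: 20 3-benzyloxy-2-hydroxybenzaldehyde
Product: 21 3-benzyloxy-2-methoxybenzaldehyde
Conditions: MeI, K2CO3, DMF, rt
Reagents that add atoms: iodomethane, CI
Why: Williamson methylation of the remaining phenol.

Step 11
Reactants: 21 3-benzyloxy-2-methoxybenzaldehyde
Product: 22 3-benzyloxy-6-bromo-2-methoxybenzaldehyde
Conditions: NBS, DMF, rt, dark
Reagents that add atoms: N-bromosuccinimide, O=C1CCC(=O)N1Br
Why: Electrophilic aromatic bromination should go para to the in-plane benzyloxy group (C6), as with 2,3-dimethoxybenzaldehyde, because the C2 methoxy group is twisted out of conjugation between its two neighbours.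

Step 12
Reactants: 22 3-benzyloxy-6-bromo-2-methoxybenzaldehyde
Product: 23 1-benzyloxy-4-bromo-3-(dimethoxymethyl)-2-methoxybenzene
Conditions: HC(OMe)3, TsOH·H2O (cat.), MeOH, reflux
Reagents that add atoms: trimethyl orthoformate, COC(OC)OC; methanol, CO
Why: Acid-catalysed acetalisation, driven by the orthoformate as water scavenger, masks the aldehyde as its dimethyl acetal for the lithiation.

Step 13
Reactants: 23 1-benzyloxy-4-bromo-3-(dimethoxymethyl)-2-methoxybenzene; 17 2-benzyloxy-4,5-dimethoxy-7-methyl-1-naphthaldehyde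
Product: 25 (2-benzyloxy-4,5-dimethoxy-7-methylnaphthalen-1-yl)[4-benzyloxy-2-(dimethoxymethyl)-3-methoxyphenyl]methanol (racemic), via aryllithium 24 (not isolated)
Conditions: n-BuLi, THF, −78 °C; then 17, −78 to 0 °C; aq. NH4Cl
Reagents that add atoms: none
Why: Bromine–lithium exchange at −78 °C is faster than any attack on the benzyl ether or acetal, and the aryllithium should add to the non-enolisable aldehyde (1,2-carbonyl addition) to give the racemic diaryl carbinol, whose stereocentre is lost later.

Step 14
Reactants: 25 (2-benzyloxy-4,5-dimethoxy-7-methylnaphthalen-1-yl)[4-benzyloxy-2-(dimethoxymethyl)-3-methoxyphenyl]methanol; 26 methyl propiolate (5 equiv)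
Product: 30 methyl 6-benzyloxy-1-(2-benzyloxy-4,5-dimethoxy-7-methylnaphthalen-1-yl)-4-hydroxy-5-methoxy-2-naphthoate, via cyclic methyl acetal 27 (not isolated), via isobenzofuran 28 (not isolated), via oxygen-bridged adduct 29 (not isolated)
Conditions: AcOH, PhMe, 90 °C, sealed tube; then TsOH·H2O (cat.), 60 °C
Reagents that add atoms: none
Why: Acid should close hydroxy acetal 25 to the cyclic acetal 27 and remove a second methanol to give the o-quinoid isobenzofuran 28, which adds methyl propiolate in an intermolecular [4+2] cycloaddition forming C1'–C2' and C3'–C4' to give adduct 29; the closest known reaction is the trapping of 1-arylisobenzofurans, released from hydroxy acetals in acetic acid, by acetylenic esters to give 1-aryl-4-hydroxynaphthoates. Ring Y is closed by this cycloaddition as a six-membered carbocycle, suprafacial on both partners, with the furan oxygen left as a C1'–O–C4' bridge and the benzene sextet of ring Z regained as driving force. The two bridgehead stereocentres of 29 (C1' and C4') form as a racemic pair under no control and both are erased on aromatisation, so no stereocentre has to be set. The step needs the ester-bearing alkyne carbon to bond to C1': the HOMO of 28 has its larger terminal coefficient at the unsubstituted C4', reinforced by the C6' benzyloxy donor conjugated to C4' through C5' and C4a', and this carbon pairs with the unsubstituted beta carbon of the propiolate in an asynchronous transition state whose advanced C3'–C4' bond keeps the ester away from the twisted naphthyl group until late. The step also needs the bridge to open at C1': ionisation there gives a cation flanked by two arenes, para to the C6' benzyloxy group through C8a', and allylic through C2'–C3' with the ester on the nodal carbon, whereas ionisation at C4' would place charge on the ester-bearing carbon, so the oxygen stays on C4' and loss of the C4' proton gives naphthol 30. The benzyl ethers, methyl ethers and ester should be stable to the acetic and catalytic sulfonic acid.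

Step 15
Reactants: 30 methyl 6-benzyloxy-1-(2-benzyloxy-4,5-dimethoxy-7-methylnaphthalen-1-yl)-4-hydroxy-5-methoxy-2-naphthoate
Product: 31 7-benzyloxy-4-(2-benzyloxy-4,5-dimethoxy-7-methylnaphthalen-1-yl)-3-(hydroxymethyl)-8-methoxynaphthalen-1-ol
Conditions: LiAlH4, THF, 0 °C to rt; aq. NaOH work-up
Reagents that add atoms: none
Why: After deprotonating the naphthol, LiAlH4 should reduce the hindered aryl ester to the primary alcohol (hydride reduction) and leave the benzyl and methyl ethers untouched.

Step 16
Reactants: 31 7-benzyloxy-4-(2-benzyloxy-4,5-dimethoxy-7-methylnaphthalen-1-yl)-3-(hydroxymethyl)-8-methoxynaphthalen-1-ol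
Product: 32 4-(2-hydroxy-4,5-dimethoxy-7-methylnaphthalen-1-yl)-8-methoxy-3-methylnaphthalene-1,7-diol (CNP0288130.0, racemic)
Conditions: H2 (1–3 atm), Pd/C, EtOAc–MeOH, HCl (cat.), rt
Reagents that add atoms: none
Why: Catalytic hydrogenolysis over Pd/C with acid should cleave both O-benzyl ethers and the naphthylmethyl C–OH bond, turning the C2' hydroxymethyl group into the methyl group.

**Compound list**

1 | 3-methoxy-5-methylphenol | COc1cc(C)cc(O)c1 | starting material
2 | 3-methoxy-5-methylphenyl N-isopropylcarbamate | COc1cc(C)cc(OC(=O)NC(C)C)c1 | intermediate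
3 | 3-methoxy-5-methylphenyl N-isopropyl-N-(trimethylsilyl)carbamate | COc1cc(C)cc(OC(=O)N(C(C)C)[Si](C)(C)C)c1 | intermediate
4 | 2-lithio-3-methoxy-5-methylphenyl N-isopropyl-N-(trimethylsilyl)carbamate | COc1cc(C)cc(OC(=O)N(C(C)C)[Si](C)(C)C)c1[Li] | intermediate
5 | 3-methoxy-5-methyl-2-(trimethylsilyl)phenyl N-isopropyl-N-(trimethylsilyl)carbamate | COc1cc(C)cc(OC(=O)N(C(C)C)[Si](C)(C)C)c1[Si](C)(C)C | intermediate
6 | 3-methoxy-5-methyl-2-(trimethylsilyl)phenyl N-isopropylcarbamate | COc1cc(C)cc(OC(=O)NC(C)C)c1[Si](C)(C)C | intermediate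
7 | 3-methoxy-5-methyl-2-(trimethylsilyl)phenol | COc1cc(C)cc(O)c1[Si](C)(C)C | intermediate
8 | 3-methoxy-5-methyl-2-(trimethylsilyl)phenyl trifluoromethanesulfonate | COc1cc(C)cc(OS(=O)(=O)C(F)(F)F)c1[Si](C)(C)C | intermediate
9 | 1,1-dimethoxyethene | C=C(OC)OC | starting material
10 | 4,4-dimethoxybut-3-en-2-one | CC(=O)C=C(OC)OC | intermediate
11 | lithium 4,4-dimethoxybuta-1,3-dien-2-olate | [Li+].[O-]C(=C)C=C(OC)OC | intermediate
12 | 1,1-dimethoxy-3-(trimethylsilyloxy)buta-1,3-diene | C=C(O[Si](C)(C)C)C=C(OC)OC | intermediate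
13 | 3-methoxy-5-methylbenzyne | COC1=CC(C)=CC#C1 | intermediate
14 | 4,4,5-trimethoxy-7-methyl-2-(trimethylsilyloxy)-1,4-dihydronaphthalene | COc1cc(C)cc2c1C(OC)(OC)C=C(O[Si](C)(C)C)C2 | intermediate
15 | 4,5-dimethoxy-7-methylnaphthalen-2-ol | COc1cc(C)cc2cc(O)cc(OC)c12 | intermediate
16 | 2-hydroxy-4,5-dimethoxy-7-methyl-1-naphthaldehyde | COc1cc(C)cc2c(C=O)c(O)cc(OC)c12 | intermediate
17 | 2-benzyloxy-4,5-dimethoxy-7-methyl-1-naphthaldehyde | COc1cc(C)cc2c(C=O)c(OCc3ccccc3)cc(OC)c12 | intermediate
18 | 2,3-dihydroxybenzaldehyde | O=Cc1cccc(O)c1O | starting material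
19 | disodium 3-formylbenzene-1,2-diolate | [Na+].[Na+].[O-]c1cccc(C=O)c1[O-] | intermediate
20 | 3-benzyloxy-2-hydroxybenzaldehyde | O=Cc1cccc(OCc2ccccc2)c1O | intermediate
21 | 3-benzyloxy-2-methoxybenzaldehyde | COc1c(OCc2ccccc2)cccc1C=O | intermediate
22 | 3-benzyloxy-6-bromo-2-methoxybenzaldehyde | COc1c(OCc2ccccc2)ccc(Br)c1C=O | intermediate
23 | 1-benzyloxy-4-bromo-3-(dimethoxymethyl)-2-methoxybenzene | COc1c(OCc2ccccc2)ccc(Br)c1C(OC)OC | intermediate
24 | [4-benzyloxy-2-(dimethoxymethyl)-3-methoxyphenyl]lithium | COc1c(OCc2ccccc2)ccc([Li])c1C(OC)OC | intermediate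
25 | (2-benzyloxy-4,5-dimethoxy-7-methylnaphthalen-1-yl)[4-benzyloxy-2-(dimethoxymethyl)-3-methoxyphenyl]methanol (racemic) | COc1c(OCc2ccccc2)ccc(C(O)c2c(OCc3ccccc3)cc(OC)c3c(OC)cc(C)cc23)c1C(OC)OC | intermediate
26 | methyl propiolate | C#CC(=O)OC | starting material
27 | 6-benzyloxy-3-(2-benzyloxy-4,5-dimethoxy-7-methylnaphthalen-1-yl)-1,7-dimethoxy-1,3-dihydroisobenzofuran (diastereomer mixture, racemic) | COC1OC(c2c(OCc3ccccc3)cc(OC)c3c(OC)cc(C)cc23)c2ccc(OCc3ccccc3)c(OC)c12 | intermediate
28 | 5-benzyloxy-1-(2-benzyloxy-4,5-dimethoxy-7-methylnaphthalen-1-yl)-4-methoxyisobenzofuran | COc1c(OCc2ccccc2)ccc2c(-c3c(OCc4ccccc4)cc(OC)c4c(OC)cc(C)cc34)occ12 | intermediate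
29 | methyl 6-benzyloxy-1-(2-benzyloxy-4,5-dimethoxy-7-methylnaphthalen-1-yl)-5-methoxy-1,4-dihydro-1,4-epoxynaphthalene-2-carboxylate (racemic) | COC(=O)C1=CC2OC1(c1c(OCc3ccccc3)cc(OC)c3c(OC)cc(C)cc13)c1ccc(OCc3ccccc3)c(OC)c21 | intermediate
30 | methyl 6-benzyloxy-1-(2-benzyloxy-4,5-dimethoxy-7-methylnaphthalen-1-yl)-4-hydroxy-5-methoxy-2-naphthoate (racemic axis) | COC(=O)c1cc(O)c2c(OC)c(OCc3ccccc3)ccc2c1-c1c(OCc2ccccc2)cc(OC)c2c(OC)cc(C)cc12 | intermediate
31 | 7-benzyloxy-4-(2-benzyloxy-4,5-dimethoxy-7-methylnaphthalen-1-yl)-3-(hydroxymethyl)-8-methoxynaphthalen-1-ol (racemic axis) | OCc1cc(O)c2c(OC)c(OCc3ccccc3)ccc2c1-c1c(OCc2ccccc2)cc(OC)c2c(OC)cc(C)cc12 | intermediate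
32 | 4-(2-hydroxy-4,5-dimethoxy-7-methylnaphthalen-1-yl)-8-methoxy-3-methylnaphthalene-1,7-diol (CNP0288130.0, racemic axis) | COc1cc(C)cc2c(-c3c(C)cc(O)c4c(OC)c(O)ccc34)c(O)cc(OC)c12 | target

**Totals**

Total step count: 16. Longest linear sequence: 10 steps (steps 1, 2, 3, 6, 7, 8, 13, 14, 15, 16).

**Steps most likely to fail**

1. Step 14. The cycloaddition may run in the reverse regiochemical sense, with the ester carbon bonding to C4' because of crowding at the aryl-bearing terminus, or the isobenzofuran may oligomerise before it is trapped. The fallback sets out from 25 and keeps the isobenzofuran route but removes the regiochemical question with a symmetrical dienophile. 25 is heated with dimethyl acetylenedicarboxylate and AcOH in PhMe, then with catalytic TsOH·H2O, so that 28 is trapped as the oxygen-bridged diester, dimethyl 6-benzyloxy-1-(2-benzyloxy-4,5-dimethoxy-7-methylnaphthalen-1-yl)-5-methoxy-1,4-dihydro-1,4-epoxynaphthalene-2,3-dicarboxylate F1. This should open in the same flask to dimethyl 6-benzyloxy-1-(2-benzyloxy-4,5-dimethoxy-7-methylnaphthalen-1-yl)-4-hydroxy-5-methoxynaphthalene-2,3-dicarboxylate F2. KOH in aqueous ethylene glycol at 120 °C should saponify both esters to 6-benzyloxy-1-(2-benzyloxy-4,5-dimethoxy-7-methylnaphthalen-1-yl)-4-hydroxy-5-methoxynaphthalene-2,3-dicarboxylic acid F3. Heating F3 in DMSO at about 150 °C should remove only the C3' carboxyl, which lies ortho to the C4' hydroxyl and decarboxylates through the keto tautomer as 1-hydroxy-2-naphthoic acids do, giving 6-benzyloxy-1-(2-benzyloxy-4,5-dimethoxy-7-methylnaphthalen-1-yl)-4-hydroxy-5-methoxy-2-naphthoic acid F4. LiAlH4 in THF should reduce F4 to the carbinol, and the fallback comes back to the route at 31.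

2. Step 6. Fluoride may strip the silyl group from diene 12 before it meets the aryne, [2+2] or ene pathways may compete with the [4+2] mode, and the naphtholate set free may be arylated by further aryne. The fallback sets out from 8 and builds ring W by a polar aryne insertion and a condensation. 8 is treated with methyl acetoacetate and CsF in MeCN at 80 °C (aryne acyl-alkylation; the enolate carbon adds to the aryne carbon remote from the methoxy group and the acetyl group moves to the carbon beside it) to give methyl 2-(2-acetyl-3-methoxy-5-methylphenyl)acetate F5. NaOMe in MeOH under argon (intramolecular Claisen condensation) should give 8-methoxy-6-methylnaphthalene-1,3-diol F6. One equivalent of BnBr with K2CO3 in acetone should alkylate the 3-hydroxyl, the 1-hydroxyl being held in a hydrogen bond to the peri methoxy group, giving 3-benzyloxy-8-methoxy-6-methylnaphthalen-1-ol F7. MeI with K2CO3 in DMF should then give 2-benzyloxy-4,5-dimethoxy-7-methylnaphthalene F8. Vilsmeier–Haack formylation (POCl3, DMF) at C1, which is ortho to the benzyloxy and para to the C4 methoxy group, brings the fallback back to the route at 17.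

3. Step 16. Hydrogenolysis of the primary benzylic C–O bond may stall once the benzyl ethers are gone, and forcing it may begin to saturate a naphthalene ring. The fallback sets out from 31 and activates the carbinol first. CBr4 and PPh3 in CH2Cl2 at 0 °C (Appel reaction, to which the phenol is inert) should give 7-benzyloxy-4-(2-benzyloxy-4,5-dimethoxy-7-methylnaphthalen-1-yl)-3-(bromomethyl)-8-methoxynaphthalen-1-ol F9. H2 over Pd/C with NaOAc in EtOAc–MeOH should then cleave the C–Br bond and both benzyl ethers under mild conditions, and the fallback comes back to the route at 32.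

**Further compounds**

F1 | step 14 | dimethyl 6-benzyloxy-1-(2-benzyloxy-4,5-dimethoxy-7-methylnaphthalen-1-yl)-5-methoxy-1,4-dihydro-1,4-epoxynaphthalene-2,3-dicarboxylate (racemic) | COC(=O)C1=C(C(=O)OC)C2OC1(c1c(OCc3ccccc3)cc(OC)c3c(OC)cc(C)cc13)c1ccc(OCc3ccccc3)c(OC)c21
F2 | step 14 | dimethyl 6-benzyloxy-1-(2-benzyloxy-4,5-dimethoxy-7-methylnaphthalen-1-yl)-4-hydroxy-5-methoxynaphthalene-2,3-dicarboxylate | COC(=O)c1c(O)c2c(OC)c(OCc3ccccc3)ccc2c(-c2c(OCc3ccccc3)cc(OC)c3c(OC)cc(C)cc23)c1C(=O)OC
F3 | step 14 | 6-benzyloxy-1-(2-benzyloxy-4,5-dimethoxy-7-methylnaphthalen-1-yl)-4-hydroxy-5-methoxynaphthalene-2,3-dicarboxylic acid | OC(=O)c1c(O)c2c(OC)c(OCc3ccccc3)ccc2c(-c2c(OCc3ccccc3)cc(OC)c3c(OC)cc(C)cc23)c1C(=O)O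
F4 | step 14 | 6-benzyloxy-1-(2-benzyloxy-4,5-dimethoxy-7-methylnaphthalen-1-yl)-4-hydroxy-5-methoxy-2-naphthoic acid | OC(=O)c1cc(O)c2c(OC)c(OCc3ccccc3)ccc2c1-c1c(OCc2ccccc2)cc(OC)c2c(OC)cc(C)cc12
F5 | step 6 | methyl 2-(2-acetyl-3-methoxy-5-methylphenyl)acetate | COC(=O)Cc1cc(C)cc(OC)c1C(C)=O
F6 | step 6 | 8-methoxy-6-methylnaphthalene-1,3-diol | COc1cc(C)cc2cc(O)cc(O)c12
F7 | step 6 | 3-benzyloxy-8-methoxy-6-methylnaphthalen-1-ol | COc1cc(C)cc2cc(OCc3ccccc3)cc(O)c12
F8 | step 6 | 2-benzyloxy-4,5-dimethoxy-7-methylnaphthalene | COc1cc(C)cc2cc(OCc3ccccc3)cc(OC)c12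
F9 | step 16 | 7-benzyloxy-4-(2-benzyloxy-4,5-dimethoxy-7-methylnaphthalen-1-yl)-3-(bromomethyl)-8-methoxynaphthalen-1-ol | BrCc1cc(O)c2c(OC)c(OCc3ccccc3)ccc2c1-c1c(OCc2ccccc2)cc(OC)c2c(OC)cc(C)cc12
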